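The plan cuts ring A across its C4–C5 and C6–C1 bonds. Ring A atoms C1 (CO2Me), C2 (O), C3–H and C4 (CH3) map onto C3–C6 of a 4-alkoxy-6-methyl-2-pyrone-3-carboxylate. C5–H and C6–OAr are the two sp carbons of an ethynyl ether that already bears ring B. One inverse-electron-demand [4+2] cycloaddition with loss of CO2 therefore builds the complete benzoate. It also brings in the crowded Ar–O–Ar oxygen without any substitution on an arene. The precursors are the MOM-protected pyrone 6 and the aryl ethynyl ether 19, whose benzylic alcohol is also a MOM ether. One acid treatment and a phenol-selective prenylation finish the route.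

Key step: step 9

Assumption: the target has no stereocentre, no configurable double bond and no axis hindered enough to be resolved, so it is achiral and needs no enantiocontrol; the constitution is taken exactly as drawn.

Step 1
Reactants: 1 2,2,6-trimethyl-4H-1,3-dioxin-4-one; 2 dimethyl malonate
Product: 5 methyl 4-hydroxy-6-methyl-2-oxo-2H-pyran-3-carboxylate, via acetylketene 3 (not isolated), via dimethyl acetoacetylmalonate 4 (not isolated)
Conditions: 2, NaH, diglyme, 0 °C to rt; then 1 added slowly, 115 °C; aq HCl, acid–base extraction
Reagents that add atoms: none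
Why: Thermal retro-[4+2] cleavage of the dioxinone releases acetylketene at low concentration, the dissolved sodium malonate C-acylates it (acylketene trapping, the dioxinone counterpart of diketene acetoacetylation), and the enolised terminal ketone of 4 lactonises onto one malonate ester with loss of methanol to give the acidic 4-hydroxy-2-pyrone.

Step 2
Reactants: 5 methyl 4-hydroxy-6-methyl-2-oxo-2H-pyran-3-carboxylate
Product: 6 methyl 4-(methoxymethoxy)-6-methyl-2-oxo-2H-pyran-3-carboxylate
Conditions: MOMCl, i-Pr2NEt, CH2Cl2, 0 °C; neutral work-up, Et3N-deactivated silica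
Reagents that add atoms: chloromethyl methyl ether, COCCl
Why: Williamson-type O-alkylation of a vinylogous carboxylic acid, in which the pyronate meets the hard oxocarbenium-like electrophile at its charge-rich 4-oxygen (C3 is blocked by the ester), so the 2-pyrone diene is kept.

Step 3
Reactants: 7 2,4-dimethoxybenzaldehyde
Product: 9 2,4-dimethoxyphenol, via 2,4-dimethoxyphenyl formate 8 (not isolated)
Conditions: mCPBA, CH2Cl2, 0 °C to rt; then MeOH, K2CO3 (cat.), rt
Reagents that add atoms: mCPBA, OOC(=O)c1cccc(Cl)c1
Why: Baeyer–Villiger (Dakin-type) oxidation, in which the electron-rich aryl group migrates in preference to hydrogen in the Criegee adduct, and the labile aryl formate is then methanolysed.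

Step 4
Reactants: 9 2,4-dimethoxyphenol
Product: 11 2-hydroxy-3,5-dimethoxybenzaldehyde, via 2-(hydroxymethyl)-4,6-dimethoxyphenol 10 (not isolated)
Conditions: MgCl2, Et3N, (CH2O)n, MeCN, reflux; aq HCl
Reagents that add atoms: formaldehyde (as paraformaldehyde), C=O
Why: Casnati–Skattebøl ortho-formylation, in which the magnesium phenoxide delivers coordinated formaldehyde to the only free ortho carbon and a second formaldehyde oxidises the resulting magnesium salicyl alkoxide by Oppenauer-type hydride transfer.

Step 5
Reactants: 11 2-hydroxy-3,5-dimethoxybenzaldehyde; 12 trichloroethylene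
Product: 14 2-[(E)-1,2-dichloroethenyloxy]-3,5-dimethoxybenzaldehyde, via dichloroacetylene 13 (not isolated)
Conditions: K2CO3, DMF, 70 °C, N2
Reagents that add atoms: none
Why: Carbonate dehydrochlorinates trichloroethylene and the phenoxide adds anti to the transient dichloroacetylene (the standard phenol/trichloroethylene route to (E)-1,2-dichlorovinyl ethers); using the non-enolisable aldehyde here means a phenol never has to be told apart from a benzylic alcohol.

Step 6
Reactants: 14 2-[(E)-1,2-dichloroethenyloxy]-3,5-dimethoxybenzaldehyde
Product: 15 {2-[(E)-1,2-dichloroethenyloxy]-3,5-dimethoxyphenyl}methanol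
Conditions: NaBH4, MeOH, 0 °C
Reagents that add atoms: none
Why: Chemoselective borohydride reduction of the aryl aldehyde, to which the dichlorovinyl ether and aryl ethers are inert, so the new primary alcohol is the only hydroxyl group in 15.

Step 7
Reactants: 15 {2-[(E)-1,2-dichloroethenyloxy]-3,5-dimethoxyphenyl}methanol
Product: 16 2-[(E)-1,2-dichloroethenyloxy]-1,5-dimethoxy-3-[(methoxymethoxy)methyl]benzene
Conditions: MOMCl, i-Pr2NEt, CH2Cl2, 0 °C to rt
Reagents that add atoms: chloromethyl methyl ether, COCCl
Why: Routine acetal-forming O-alkylation of a primary benzylic alcohol under amine base; MOM is chosen because it tolerates n-BuLi and long heating and later falls together with the ring A MOM group.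

Step 8
Reactants: 16 2-[(E)-1,2-dichloroethenyloxy]-1,5-dimethoxy-3-[(methoxymethoxy)methyl]benzene
Product: 19 2-(ethynyloxy)-1,5-dimethoxy-3-[(methoxymethoxy)methyl]benzene, via chloroethynyl ether 17 (not isolated), via lithium aryloxyacetylide 18 (not isolated)
Conditions: n-BuLi (2.2 equiv), THF, −78 to −40 °C; H2O, −78 °C; fast filtration through Et3N-deactivated silica, used at once
Reagents that add atoms: none
Why: Established dichlorovinyl ether to ynol ether conversion, in which lithiation of the vinylic C–H and loss of LiCl give the chloroalkyne, chlorine–lithium exchange gives the acetylide and water protonates it, all at temperatures where ring lithiation between the methoxy groups is too slow to compete.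

Step 9
Reactants: 6 methyl 4-(methoxymethoxy)-6-methyl-2-oxo-2H-pyran-3-carboxylate; 19 2-(ethynyloxy)-1,5-dimethoxy-3-[(methoxymethoxy)methyl]benzene
Product: 21 methyl 2-{2,4-dimethoxy-6-[(methoxymethoxy)methyl]phenoxy}-6-(methoxymethoxy)-4-methylbenzoate, via bridged lactone 20 (not isolated)
Conditions: 6 (1.5 equiv), 19, BHT (cat.), PhMe (1 M), base-washed sealed tube, 120 °C
Reagents that add atoms: none
Why: The diene C3=C4–C5=C6 of 6, lowered in energy by the ester and the lactone carbonyl, combines with the oxygen-raised HOMO of 19 in a concerted but markedly asynchronous inverse-electron-demand Diels–Alder reaction, the pyrone C6–CH bond forming ahead of the C3–C(OAr) bond, to give the 2-oxabicyclo[2.2.2]octadienone 20. At this temperature 20 should not persist, since retro-[4+2] extrusion of CO2 is driven by aromatisation and makes the formation of benzoate 21 irreversible. The closest known reaction type is the benzannulation of 2-pyrone-3-carboxylates with alkoxyacetylenes, ynamines and ketene acetals. Ring A is closed by an intermolecular [4+2] cycloaddition that sets its C4–C5 and C6–C1 bonds in one operation, and no stereocentre remains because both bridgeheads of 20 become sp2. The only selectivity needed is regiochemical and rests on matched polarisation: the nucleophilic ≡CH terminus attacks pyrone C6, the vinylogous acceptor site of both carbonyls, negative charge collects on the malonate-like C3 (further enriched by the 4-OMOM donor), and C3 bonds to the oxygen-stabilised cationic carbon, while the small CH end also fits best beside the 6-methyl group. An aryl ynol ether has no β-hydrogen for the retro-ene fragmentation that destroys alkyl ynol ethers on heating, a MOM ether cannot undergo the Claisen shift open to a prenyl ether, and excess cheap pyrone, high concentration and BHT help the cycloaddition outrun oligomerisation of 19.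

Step 10
Reactants: 21 methyl 2-{2,4-dimethoxy-6-[(methoxymethoxy)methyl]phenoxy}-6-(methoxymethoxy)-4-methylbenzoate
Product: 22 methyl 2-hydroxy-6-[2-(hydroxymethyl)-4,6-dimethoxyphenoxy]-4-methylbenzoate
Conditions: conc. HCl (cat.), MeOH, 45 °C
Reagents that add atoms: none
Why: Acid-catalysed transacetalisation to methanol (MOM cleavage) frees both hydroxyls at once; methanol keeps the methyl ester intact, disfavours eight-membered lactonisation and captures the methoxymethyl cation, and the benzylic carbon is meta to both methoxy groups and so resists ionisation.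

Step 11
Reactants: 22 methyl 2-hydroxy-6-[2-(hydroxymethyl)-4,6-dimethoxyphenoxy]-4-methylbenzoate
Product: 23 methyl 2-[2-(hydroxymethyl)-4,6-dimethoxyphenoxy]-4-methyl-6-[(3-methylbut-2-en-1-yl)oxy]benzoate (target)
Conditions: prenyl bromide (1.1 equiv), K2CO3, acetone, 50 °C
Reagents that add atoms: prenyl bromide (1-bromo-3-methylbut-2-ene), CC(C)=CCBr
Why: Williamson ether synthesis in which carbonate deprotonates only the salicylate phenol and not the benzylic alcohol, and the phenoxide displaces the primary allylic bromide by SN2; the prenyl ether is installed last so that it never meets heat or acid.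

Compound list
1 | 2,2,6-trimethyl-4H-1,3-dioxin-4-one | CC1=CC(=O)OC(C)(C)O1 | starting material
2 | dimethyl malonate | COC(=O)CC(=O)OC | starting material
3 | acetylketene (but-1-ene-1,3-dione), not isolated | CC(=O)C=C=O | intermediate
4 | dimethyl acetoacetylmalonate (dimethyl 2-(3-oxobutanoyl)propanedioate, formed as its sodium enolate), not isolated | COC(=O)C(C(=O)OC)C(=O)CC(C)=O | intermediate
5 | methyl 4-hydroxy-6-methyl-2-oxo-2H-pyran-3-carboxylate | COC(=O)C1=C(O)C=C(C)OC1=O | intermediate
6 | methyl 4-(methoxymethoxy)-6-methyl-2-oxo-2H-pyran-3-carboxylate | COCOC1=C(C(=O)OC)C(=O)OC(C)=C1 | intermediate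
7 | 2,4-dimethoxybenzaldehyde | COc1ccc(C=O)c(OC)c1 | starting material
8 | 2,4-dimethoxyphenyl formate, not isolated | COc1ccc(OC=O)c(OC)c1 | intermediate
9 | 2,4-dimethoxyphenol | COc1ccc(O)c(OC)c1 | intermediate
10 | 2-(hydroxymethyl)-4,6-dimethoxyphenol (present as its magnesium salt), not isolated | OCc1cc(OC)cc(OC)c1O | intermediate
11 | 2-hydroxy-3,5-dimethoxybenzaldehyde | O=Cc1cc(OC)cc(OC)c1O | intermediate
12 | trichloroethylene | ClC=C(Cl)Cl | starting material
13 | dichloroacetylene, not isolated | ClC#CCl | intermediate
14 | 2-[(E)-1,2-dichloroethenyloxy]-3,5-dimethoxybenzaldehyde | Cl/C=C(/Cl)Oc1c(C=O)cc(OC)cc1OC | intermediate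
15 | {2-[(E)-1,2-dichloroethenyloxy]-3,5-dimethoxyphenyl}methanol | Cl/C=C(/Cl)Oc1c(CO)cc(OC)cc1OC | intermediate
16 | 2-[(E)-1,2-dichloroethenyloxy]-1,5-dimethoxy-3-[(methoxymethoxy)methyl]benzene | Cl/C=C(/Cl)Oc1c(COCOC)cc(OC)cc1OC | intermediate
17 | 2-(chloroethynyloxy)-1,5-dimethoxy-3-[(methoxymethoxy)methyl]benzene, not isolated | ClC#COc1c(COCOC)cc(OC)cc1OC | intermediate
18 | lithium {2,4-dimethoxy-6-[(methoxymethoxy)methyl]phenoxy}acetylide, not isolated | [Li]C#COc1c(COCOC)cc(OC)cc1OC | intermediate
19 | 2-(ethynyloxy)-1,5-dimethoxy-3-[(methoxymethoxy)methyl]benzene | C#COc1c(COCOC)cc(OC)cc1OC | intermediate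
20 | methyl 8-{2,4-dimethoxy-6-[(methoxymethoxy)methyl]phenoxy}-5-(methoxymethoxy)-1-methyl-3-oxo-2-oxabicyclo[2.2.2]octa-5,7-diene-4-carboxylate (racemic, transient), not isolated | COC(=O)C12C(=O)OC(C)(C=C1OCOC)C=C2Oc1c(COCOC)cc(OC)cc1OC | intermediate
21 | methyl 2-{2,4-dimethoxy-6-[(methoxymethoxy)methyl]phenoxy}-6-(methoxymethoxy)-4-methylbenzoate | COC(=O)c1c(OCOC)cc(C)cc1Oc1c(COCOC)cc(OC)cc1OC | intermediate
22 | methyl 2-hydroxy-6-[2-(hydroxymethyl)-4,6-dimethoxyphenoxy]-4-methylbenzoate | COC(=O)c1c(O)cc(C)cc1Oc1c(CO)cc(OC)cc1OC | intermediate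
23 | methyl 2-[2-(hydroxymethyl)-4,6-dimethoxyphenoxy]-4-methyl-6-[(3-methylbut-2-en-1-yl)oxy]benzoate (achiral) | COC(=O)c1c(OCC=C(C)C)cc(C)cc1Oc1c(CO)cc(OC)cc1OC | target

Total step count: 11.
Longest linear sequence: 9 steps (7 to 23, steps 3–11). The pyrone branch (steps 1–2) joins at step 9.

Steps most likely to fail

Step 9. The cycloaddition is slowed by the 4-alkoxy donor and the 6-methyl group. It may be outrun by thermal oligomerisation or adventitious hydration of the ynol ether. The fallback sets out from 6 and makes the diaryl ether bond by copper catalysis instead.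
- 6 is heated in toluene with the far more nucleophilic 1,1-bis(trimethylsilyloxy)ethene, C=C(O[Si](C)(C)C)O[Si](C)(C)C. The same cycloaddition and CO2 loss, followed by loss of silanol and an aqueous methanol work-up, should give methyl 2-hydroxy-6-(methoxymethoxy)-4-methylbenzoate F1.
- F1 then undergoes a ligand-accelerated Ullmann coupling with commercial 2-bromo-3,5-dimethoxybenzaldehyde, O=Cc1cc(OC)cc(OC)c1Br (CuI, N,N-dimethylglycine, Cs2CO3, dioxane, 100 °C). The ortho formyl group activates the bromide, and the coupling should give methyl 2-(2-formyl-4,6-dimethoxyphenoxy)-6-(methoxymethoxy)-4-methylbenzoate F2.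
- NaBH4 in MeOH at 0 °C reduces the aldehyde to methyl 2-[2-(hydroxymethyl)-4,6-dimethoxyphenoxy]-6-(methoxymethoxy)-4-methylbenzoate F3.
- The acid methanolysis of step 10 removes the remaining MOM group, and the fallback comes back to the route at 22.

Step 2. Two processes may spoil the step. Alkylation may stray to the lactone carbonyl oxygen. The acetal may also be lost from the vinylogous-ester oxygen by hydrolysis during work-up and chromatography. The fallback sets out from 5 and replaces alkylation with a redox condensation and a robust ether.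
- Mitsunobu reaction with benzyl alcohol (PPh3, DIAD, THF, 0 °C to rt), which is known to alkylate 4-hydroxy-2-pyrones at the 4-oxygen, should give methyl 4-(benzyloxy)-6-methyl-2-oxo-2H-pyran-3-carboxylate F4.
- Cycloaddition of F4 with 19 under the conditions of step 9 should give methyl 2-(benzyloxy)-6-{2,4-dimethoxy-6-[(methoxymethoxy)methyl]phenoxy}-4-methylbenzoate F5.
- Hydrogenolysis (H2, Pd/C, EtOAc, rt) frees the phenol as methyl 2-{2,4-dimethoxy-6-[(methoxymethoxy)methyl]phenoxy}-6-hydroxy-4-methylbenzoate F6.
- Catalytic HCl in MeOH removes the benzylic MOM group, and the fallback comes back to the route at 22.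

Step 8. The terminal ynol ether may hydrate or oligomerise during aqueous quench, concentration and chromatography. The fallback sets out from 16 and stores the alkyne in capped form.
- The acetylide 18, generated as before, is quenched with TMSCl at −78 °C. This gives the chromatography-stable ({2,4-dimethoxy-6-[(methoxymethoxy)methyl]phenoxy}ethynyl)trimethylsilane F7.
- Just before the cycloaddition, F7 is desilylated with TBAF in moist THF at −20 °C. After a short basic alumina plug the toluene solution is used directly, and the fallback comes back to the route at 19.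

Further compounds
F1 | step 9 | methyl 2-hydroxy-6-(methoxymethoxy)-4-methylbenzoate | COC(=O)c1c(O)cc(C)cc1OCOC
F2 | step 9 | methyl 2-(2-formyl-4,6-dimethoxyphenoxy)-6-(methoxymethoxy)-4-methylbenzoate | COC(=O)c1c(OCOC)cc(C)cc1Oc1c(C=O)cc(OC)cc1OC
F3 | step 9 | methyl 2-[2-(hydroxymethyl)-4,6-dimethoxyphenoxy]-6-(methoxymethoxy)-4-methylbenzoate | COC(=O)c1c(OCOC)cc(C)cc1Oc1c(CO)cc(OC)cc1OC
F4 | step 2 | methyl 4-(benzyloxy)-6-methyl-2-oxo-2H-pyran-3-carboxylate | COC(=O)C1=C(OCc2ccccc2)C=C(C)OC1=O
F5 | step 2 | methyl 2-(benzyloxy)-6-{2,4-dimethoxy-6-[(methoxymethoxy)methyl]phenoxy}-4-methylbenzoate | COC(=O)c1c(OCc2ccccc2)cc(C)cc1Oc1c(COCOC)cc(OC)cc1OC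
F6 | step 2 | methyl 2-{2,4-dimethoxy-6-[(methoxymethoxy)methyl]phenoxy}-6-hydroxy-4-methylbenzoate | COC(=O)c1c(O)cc(C)cc1Oc1c(COCOC)cc(OC)cc1OC
F7 | step 8 | ({2,4-dimethoxy-6-[(methoxymethoxy)methyl]phenoxy}ethynyl)trimethylsilane | C[Si](C)(C)C#COc1c(COCOC)cc(OC)cc1OC
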